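The closed, stirred vessel starts with its electrophile undissolved, and each earlier run shows a solid that shrinks quickly and then slowly, while little target appears.

| flask | solid electrophile | free base | protonated nucleophile | remark | time |
|---|---|---|---|---|---|
| east | 0.018 M | 0.93 equiv | 2.5 equiv | run made earlier |  |
| west | 0.018 M | 1.5 equiv | 2.5 equiv | run made earlier |  |
| south-west | 0.018 M | 1.9 equiv | 2.5 equiv | run made earlier |  |
| summer | 0.018 M | 1.20 equiv | 2.50 equiv |  | 2.5 min |
| winter | 0.018 M | 1.60 equiv | 2.50 equiv |  | 2.5 min |

| run | time / min | solid electrophile / % | target / % |
|---|---|---|---|
| east | 0.200 | 34.2 | 0 |
| east | 0.500 | 18.6 | 2.2 |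
| east | 1.00 | 15.1 | 0 |
| east | 2.50 | 13.1 | 2.5 |
| west | 0.667 | 17.4 | 1.7 |
| west | 1.33 | 14.8 | 1.0 |
| west | 2.00 | 13.8 | 3.3 |
| west | 2.50 | 12.6 | 3.4 |
| south-west | 0.200 | 34.9 | 0 |
| south-west | 0.500 | 19.0 | 1.1 |
| south-west | 1.00 | 13.7 | 0 |
| south-west | 2.50 | 9.9 | 2.9 |

(readings scatter by 1 percentage point)

- part of the solid electrophile that has reacted (what has only dissolved counts as not reacted) at the end, summer
- part of the solid electrophile that has reacted (what has only dissolved counts as not reacted) at the end, winter
- what raising the equivalents of free base from its lowest to its highest value here does to the part of the solid electrophile that has reacted (what has only dissolved counts as not reacted) (changes below 5 percentage points count as none) (it rises / it falls / no change)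

- the earlier runs were read with a standard deviation of 1 percentage point
- at the start none of the solid electrophile is in solution
- what has only dissolved of solid electrophile counts as not reacted

With the main step by itself, whatever leaves the solid would count as reacted, and the east run would stand at 86.9% reacted at 2.50 min. But target reads 2.5% there. Adding dissolving as a process of its own gives the curve two ends. Early in the east run the solid loses 16 percentage points between 0.200 min and 0.500 min, a far faster fall than the 2 points between 1.00 min and 2.50 min. This reckoning reads the early fall as dissolving and takes the solution as full in the tail, where solid enters at the pace reaction makes room.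

To join the ends, each tail is run straight back to time zero. This reckoning reads the solid missing there as gone into solution unreacted: 83.6% in east, 82.7% in west and 83.8% in south-west. Their mean, 83.3%, is the saturation share: the solubility as a share of the charge, a reading worth 15.0 mM. While solid is left and the solution stays full, the reacted part is the charge minus the saturation share minus the solid left. Whatever target turns into next is still counted by this subtraction.

Free base enters through the solid left at the end, which is interpolated between the runs. That gives 3.79% reacted for summer and 4.73% for winter, each uncertain by about 1 point or more. The gap of 0.94 points is smaller than the margin, so this reckoning expects no change.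

The forecast, which took the solid column as “everything still unreacted, dissolved or not”, differs on the amounts: 87.4% for summer and 88.6% for winter, with no change for the trend. The simulation gives 5.02% for summer and 5.80% for winter, and for the trend no change, a change of 0.78 points.

    electrophile + nucleophile → acid set free + target (k = 0.630 M⁻¹ s⁻¹)
    nucleophile + acid set free ⇌ protonated nucleophile, settled at all times (K = 7.70 × 10⁵ M⁻¹)
    acid set free + free base ⇌ salt of the base (K = 1.50 × 10⁶ M⁻¹, k = 6.80 M⁻¹ s⁻¹)
    electrophile + target → side product (k = 0.230 M⁻¹ s⁻¹)
    solid electrophile ⇌ electrophile, rate k5*(cs5 - [electrophile]) while solid is left; crystals form when [electrophile] > cs5 (solubility = 15.0 mM, k = 0.130 s⁻¹)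
    target ⇌ isomer of the product (K = 0.910, k = 0.0240 s⁻¹)

In summer at 2.50 min, electrophile is made at 0.993 times the rate at which it is used, and it stands at 83.1% at 1.25 min and at 83.0% at 2.50 min, while the solid falls by 2.9 points over that stretch. The charge minus the saturation share 83.3% minus summer's 12.0% of solid gives 4.70%, beside the simulated 5.02%. A neighbour of summer charged with 4.80 equiv of free base keeps 7.23% of solid at 2.50 min, so the same subtraction gives 9.47%, and that flask has reacted 10.1%.

The runs come from a simulation on assumed constants; noise was put on by code.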